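**Retrosynthetic overview**

1. The target is the isofraxidin ether and C3 acetate of 9-epi-drim-7-ene-3α,11-diol (22). The acetate and the aryl ether C11–O (Mitsunobu) are disconnected last.
2. Diol 22 goes back to the trans-fused 7-silyloxy-Δ6 cycloadduct 15: enol ether → C7 ketone → more substituted enol triflate → C7=C8 alkene; C3 is inverted by oxidation and LiBH(s-Bu)3 reduction.
3. Cycloadduct 15 comes from the acyclic trienoate 14 by one intramolecular Diels–Alder reaction that forms C5–C10 and C8–C9. Rings A and B close together; no ring exists before this step.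
4. The strategy rests on ring B: a cyclohexene whose fusion bond C5–C10 and bond C8–C9 are 1,4-related across C6/C7, with the CH2O carbon C11 axial on C9 and trans to the C10 methyl. A (Z)-3-methyl-2-enoate dienophile transfers exactly this relationship.
5. Trienoate 14 is assembled from (R)-pantolactone (C2–C5 with the C4 gem-dimethyl and the C3 oxygen), methyl (Z)-3-iodobut-2-enoate (C9–C11 and the C10 methyl; B-alkyl Suzuki coupling at C1–C10) and diethyl (2-oxobutyl)phosphonate (C6–C8 and the C8 methyl).

Key step: step 11

Assumption: the decalin is numbered as a drimane (ring A = C1–C5, C10; ring B = C5–C10; C11 = CH2O carbon on C9). α/β refer to the usual orientation with the C10 methyl β. "9-epi" means C11 is α (axial, trans to the C10 methyl). In this numbering the target is 3R,5R,9R,10S: 3α-OAc, 5α-H, 9β-H.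

**Route**

Step 1
Reactants: 1 (R)-pantolactone
Product: 2 (R)-3-(tert-butyldimethylsilyloxy)-4,4-dimethyldihydrofuran-2(3H)-one
Conditions: TBSCl, imidazole, DMF, rt
Reagents that add atoms: tert-butyldimethylsilyl chloride, CC(C)(C)[Si](C)(C)Cl
Why: Imidazole-promoted silylation of the hindered α-hydroxy lactone, in which the stereocentre takes no part.

Step 2
Reactants: 2 silyloxy lactone
Product: 3 (3R)-3-(tert-butyldimethylsilyloxy)-4,4-dimethyloxolan-2-ol (anomer mixture)
Conditions: i-Bu2AlH (DIBAL-H), CH2Cl2, –78 °C; aqueous work-up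
Reagents that add atoms: none
Why: Partial lactone reduction, which stops at the tetrahedral aluminium hemiacetal at –78 °C and gives the lactol on work-up.

Step 3
Reactants: 3 lactol
Product: 4 (3S)-3-(tert-butyldimethylsilyloxy)-2,2-dimethylpent-4-en-1-ol
Conditions: Ph3PCH3Br, KOt-Bu, THF, 0 °C to rt
Reagents that add atoms: methyltriphenylphosphonium bromide, C[P+](c1ccccc1)(c1ccccc1)c1ccccc1.[Br-]
Why: Wittig methylenation of the hydroxy aldehyde in equilibrium with the lactol, where excess ylide at low temperature should limit epimerisation of the α-silyloxy aldehyde and a 1,3 O-to-O silyl shift in the liberated alkoxide would be harmless because step 4 converts either isomer into the same bis-silyl ether.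

Step 4
Reactants: 4 alkenol
Product: 5 (3S)-3,5-bis(tert-butyldimethylsilyloxy)-4,4-dimethylpent-1-ene
Conditions: TBSOTf, 2,6-lutidine, CH2Cl2, 0 °C
Reagents that add atoms: tert-butyldimethylsilyl triflate, CC(C)(C)[Si](C)(C)OS(=O)(=O)C(F)(F)F
Why: Silylation with a silyl triflate and a hindered pyridine base, which caps a primary or a hindered secondary hydroxyl alike, so that 4 and any silyl-migrated isomer converge on 5.

Step 5
Reactants: 6 methyl but-2-ynoate
Product: 7 methyl (Z)-3-iodobut-2-enoate
Conditions: NaI, AcOH, 110 °C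
Reagents that add atoms: sodium iodide, [Na+].[I-]
Why: Conjugate hydroiodination of a 2-ynoate, a kinetic anti addition of HI that places iodine cis to the ester.

Step 6
Reactants: 5 bis-silyl alkene; 7 methyl (Z)-3-iodobut-2-enoate
Product: 9 methyl (2Z,6S)-6,8-bis(tert-butyldimethylsilyloxy)-3,7,7-trimethyloct-2-enoate, via alkylborane 8 (not isolated)
Conditions: 9-BBN, THF, rt; then 7, Pd(dppf)Cl2 (cat.), AsPh3 (cat.), Cs2CO3, DMF/H2O, rt
Reagents that add atoms: 9-borabicyclo[3.3.1]nonane, B1C2CCCC1CCC2 (its boron and ring are carried only in intermediate 8 and leave again in the coupling)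
Why: Anti-Markovnikov hydroboration of the monosubstituted alkene followed by B-alkyl Suzuki–Miyaura coupling, which retains the vinyl iodide geometry, so the chain takes the place of iodine cis to the ester and the (Z)-enoate results.

Step 7
Reactants: 9 bis-silyl (Z)-enoate
Product: 10 methyl (2Z,6S)-6-(tert-butyldimethylsilyloxy)-8-hydroxy-3,7,7-trimethyloct-2-enoate
Conditions: HF·pyridine, pyridine, THF, 0 °C to rt
Reagents that add atoms: none
Why: Buffered fluoride desilylation, which is much faster at the primary silyl ether than at the secondary one flanked by the quaternary carbon.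

Step 8
Reactants: 10 primary alcohol
Product: 11 methyl (2Z,6S)-6-(tert-butyldimethylsilyloxy)-3,7,7-trimethyl-8-oxooct-2-enoate
Conditions: Dess–Martin periodinane, CH2Cl2, rt
Reagents that add atoms: none
Why: Dess–Martin oxidation of a primary alcohol to an aldehyde that has no α-hydrogen and so can neither epimerise nor eliminate the β-silyloxy group.

Step 9
Reactants: 11 aldehyde; 12 diethyl (2-oxobutyl)phosphonate
Product: 13 methyl (2Z,6S,8E)-6-(tert-butyldimethylsilyloxy)-3,7,7-trimethyl-10-oxododeca-2,8-dienoate
Conditions: 12, NaH, THF, 0 °C; then 11, 0 to 45 °C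
Reagents that add atoms: none
Why: Horner–Wadsworth–Emmons olefination with a stabilised β-ketophosphonate anion, which gives the (E)-enone and is too weakly basic to touch the enoate.

Step 10
Reactants: 13 enone
Product: 14 methyl (2Z,6S,8E,10Z)-6,10-bis(tert-butyldimethylsilyloxy)-3,7,7-trimethyldodeca-2,8,10-trienoate
Conditions: TBSOTf, Et3N, CH2Cl2, –78 to 0 °C
Reagents that add atoms: tert-butyldimethylsilyl triflate, CC(C)(C)[Si](C)(C)OS(=O)(=O)C(F)(F)F
Why: Soft enolisation of the ethyl ketone (silyl triflate/amine), which can only occur toward the ethyl group and should give mainly the (Z)-enol ether with the terminal methyl outside the diene, while the less acidic enoate is left alone.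

Step 11
Reactants: 14 silyloxytrienoate
Product: 15 methyl 3β,7-bis(tert-butyldimethylsilyloxy)-9-epi-drim-6-en-11-oate (trans-fused; 5α-H, 8β-CH3, 9α-CO2Me, 10β-CH3)
Conditions: PhMe (0.01 M, degassed), BHT (cat.), base-washed sealed tube, 190 °C
Reagents that add atoms: none
Why: A thermal intramolecular Diels–Alder reaction of a 1,7,9-decatrienoate (known reaction type): the 2-silyloxydiene C5=C6–C7=C8 adds suprafacially across the (Z)-enoate C9=C10 in one concerted, asynchronous step that forms C5–C10 and C8–C9. Ring A closes as the six-membered tether ring (C10–C1–C2–C3–C4–C5) and ring B as the new cyclohexene (C5–C6=C7–C8–C9–C10), both in the same transition state. C9 relative to C10 is fixed by the dienophile geometry (the ester is cis to tether carbon C1 and therefore ends trans to the C10 methyl whatever the topology), and C8 follows from the (Z)-enol ether and is erased in step 13. C5 relative to C10 (trans fusion) needs the tether-anti chair transition state with the ester exo; this should be preferred because the ester-endo alternatives must either carry the diene axially on the tether chair or put C9 instead of the C10 methyl into the 1,3-diaxial site facing the axial C4 methyl, but the preference is substrate-dependent. The absolute sense comes from the C3 silyloxy group taking the equatorial site of that chair, which places the C10 methyl β and the C5 hydrogen α. Because the tether forces C5 onto the enoate β-carbon against the polarisation of the 2-silyloxydiene, activation is modest and about 190 °C should be needed.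

Step 12
Reactants: 15 cycloadduct
Product: 16 methyl 3β-(tert-butyldimethylsilyloxy)-7-oxo-9-epi-driman-11-oate (8β-CH3 as delivered)
Conditions: Bu4NF, AcOH (1:1), THF, –20 to 0 °C
Reagents that add atoms: none
Why: Buffered fluoride cleavage, which removes the silyl enol ether far faster than the hindered alkyl silyl ether and protonates the enolate at C6 under near-neutral conditions, so C9 is not epimerised (equilibration at C8 would not matter, since C8 becomes trigonal in step 13).

Step 13
Reactants: 16 ketone
Product: 17 methyl 3β-(tert-butyldimethylsilyloxy)-7-(trifluoromethylsulfonyloxy)-9-epi-drim-7-en-11-oate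
Conditions: Tf2O, 2,6-di-tert-butyl-4-methylpyridine, CH2Cl2, 0 °C to rt
Reagents that add atoms: triflic anhydride, O=S(=O)(OS(=O)(=O)C(F)(F)F)C(F)(F)F
Why: O-Triflation of the ketone with a hindered non-nucleophilic base, which loses the proton leading to the more substituted enol triflate (helped here by relief of the 1,3-diaxial contact between the C8 and C10 methyls) in a non-basic medium that leaves the C9 ester centre alone.

Step 14
Reactants: 17 enol triflate
Product: 18 methyl 3β-(tert-butyldimethylsilyloxy)-9-epi-drim-7-en-11-oate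
Conditions: Pd(OAc)2 (cat.), PPh3, HCO2H, n-Bu3N, DMF, 60 °C
Reagents that add atoms: none
Why: Palladium-catalysed formate reduction of an enol triflate (oxidative addition, formate exchange, decarboxylation, reductive elimination), which replaces OTf by H without moving the alkene.

Step 15
Reactants: 18 silyl ether
Product: 19 methyl 3β-hydroxy-9-epi-drim-7-en-11-oate
Conditions: aq. HF (48%), MeCN, rt
Reagents that add atoms: none
Why: Mildly acidic fluoride desilylation of the secondary silyl ether under non-basic conditions that should neither epimerise C9 nor shift the trisubstituted alkene.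

Step 16
Reactants: 19 3β-alcohol
Product: 20 methyl 3-oxo-9-epi-drim-7-en-11-oate
Conditions: Dess–Martin periodinane, CH2Cl2, rt
Reagents that add atoms: none
Why: Dess–Martin oxidation of the secondary alcohol under neutral conditions, which makes C3 trigonal in preparation for its inversion.

Step 17
Reactants: 20 3-ketone
Product: 21 methyl 3α-hydroxy-9-epi-drim-7-en-11-oate
Conditions: LiBH(s-Bu)3, THF, –78 °C; then H2O
Reagents that add atoms: none
Why: Reduction with a bulky trialkylborohydride, which attacks the C3 ketone along the equatorial trajectory and gives the axial 3α alcohol (the selectivity known for 4,4-dimethyl-3-oxo terpenoids), while the hindered ester is not reduced at –78 °C.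

Step 18
Reactants: 21 hydroxy ester
Product: 22 9-epi-drim-7-ene-3α,11-diol
Conditions: i-Bu2AlH (excess), CH2Cl2, –78 to 0 °C; aqueous work-up
Reagents that add atoms: none
Why: Ester reduction by a Lewis-acidic hydride, which does not enolise the ester, so C9 keeps its configuration.

Step 19
Reactants: 22 diol; 23 isofraxidin
Product: 24 7-[(3α-hydroxy-9-epi-drim-7-en-11-yl)oxy]-6,8-dimethoxy-2H-chromen-2-one
Conditions: PPh3, DIAD, THF (concentrated), 0 °C to rt
Reagents that add atoms: none
Why: Mitsunobu etherification, in which the acidic 7-hydroxycoumarin protonates the betaine and displaces the primary oxyphosphonium group at C11 (no stereocentre is touched), while the axial neopentyl-type C3 hydroxyl is too hindered to be activated.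

Step 20
Reactants: 24 ether alcohol
Product: 25 7-[(3α-acetoxy-9-epi-drim-7-en-11-yl)oxy]-6,8-dimethoxy-2H-chromen-2-one (target)
Conditions: Ac2O, DMAP (cat.), pyridine, CH2Cl2, rt to 40 °C
Reagents that add atoms: acetic anhydride, CC(=O)OC(C)=O
Why: DMAP-catalysed acylation of the hindered axial secondary alcohol, to which the coumarin lactone and the aryl alkyl ether are inert.

**Compound list**

1 | (R)-pantolactone | CC1(C)COC(=O)[C@@H]1O | starting material
2 | (R)-3-(tert-butyldimethylsilyloxy)-4,4-dimethyldihydrofuran-2(3H)-one | CC1(C)COC(=O)[C@@H]1O[Si](C)(C)C(C)(C)C | intermediate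
3 | (3R)-3-(tert-butyldimethylsilyloxy)-4,4-dimethyloxolan-2-ol (anomer mixture) | CC1(C)COC(O)[C@@H]1O[Si](C)(C)C(C)(C)C | intermediate
4 | (3S)-3-(tert-butyldimethylsilyloxy)-2,2-dimethylpent-4-en-1-ol | C=C[C@H](O[Si](C)(C)C(C)(C)C)C(C)(C)CO | intermediate
5 | (3S)-3,5-bis(tert-butyldimethylsilyloxy)-4,4-dimethylpent-1-ene | C=C[C@H](O[Si](C)(C)C(C)(C)C)C(C)(C)CO[Si](C)(C)C(C)(C)C | intermediate
6 | methyl but-2-ynoate | CC#CC(=O)OC | starting material
7 | methyl (Z)-3-iodobut-2-enoate | COC(=O)/C=C(C)\I | intermediate
8 | B-[(3S)-3,5-bis(tert-butyldimethylsilyloxy)-4,4-dimethylpentyl]-9-borabicyclo[3.3.1]nonane (not isolated) | B1(CC[C@H](O[Si](C)(C)C(C)(C)C)C(C)(C)CO[Si](C)(C)C(C)(C)C)C2CCCC1CCC2 | intermediate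
9 | methyl (2Z,6S)-6,8-bis(tert-butyldimethylsilyloxy)-3,7,7-trimethyloct-2-enoate | COC(=O)/C=C(C)\CC[C@H](O[Si](C)(C)C(C)(C)C)C(C)(C)CO[Si](C)(C)C(C)(C)C | intermediate
10 | methyl (2Z,6S)-6-(tert-butyldimethylsilyloxy)-8-hydroxy-3,7,7-trimethyloct-2-enoate | COC(=O)/C=C(C)\CC[C@H](O[Si](C)(C)C(C)(C)C)C(C)(C)CO | intermediate
11 | methyl (2Z,6S)-6-(tert-butyldimethylsilyloxy)-3,7,7-trimethyl-8-oxooct-2-enoate | COC(=O)/C=C(C)\CC[C@H](O[Si](C)(C)C(C)(C)C)C(C)(C)C=O | intermediate
12 | diethyl (2-oxobutyl)phosphonate | CCOP(=O)(CC(=O)CC)OCC | starting material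
13 | methyl (2Z,6S,8E)-6-(tert-butyldimethylsilyloxy)-3,7,7-trimethyl-10-oxododeca-2,8-dienoate | COC(=O)/C=C(C)\CC[C@H](O[Si](C)(C)C(C)(C)C)C(C)(C)/C=C/C(=O)CC | intermediate
14 | methyl (2Z,6S,8E,10Z)-6,10-bis(tert-butyldimethylsilyloxy)-3,7,7-trimethyldodeca-2,8,10-trienoate | COC(=O)/C=C(C)\CC[C@H](O[Si](C)(C)C(C)(C)C)C(C)(C)/C=C/C(O[Si](C)(C)C(C)(C)C)=C/C | intermediate
15 | methyl 3β,7-bis(tert-butyldimethylsilyloxy)-9-epi-drim-6-en-11-oate (5α-H, 8β-CH3, 10β-CH3) | COC(=O)[C@@H]1[C@@H](C)C(O[Si](C)(C)C(C)(C)C)=C[C@H]2C(C)(C)[C@@H](O[Si](C)(C)C(C)(C)C)CC[C@]12C | intermediate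
16 | methyl 3β-(tert-butyldimethylsilyloxy)-7-oxo-9-epi-driman-11-oate (8β-CH3) | COC(=O)[C@@H]1[C@@H](C)C(=O)C[C@H]2C(C)(C)[C@@H](O[Si](C)(C)C(C)(C)C)CC[C@]12C | intermediate
17 | methyl 3β-(tert-butyldimethylsilyloxy)-7-(trifluoromethylsulfonyloxy)-9-epi-drim-7-en-11-oate | COC(=O)[C@@H]1C(C)=C(OS(=O)(=O)C(F)(F)F)C[C@H]2C(C)(C)[C@@H](O[Si](C)(C)C(C)(C)C)CC[C@]12C | intermediate
18 | methyl 3β-(tert-butyldimethylsilyloxy)-9-epi-drim-7-en-11-oate | COC(=O)[C@@H]1C(C)=CC[C@H]2C(C)(C)[C@@H](O[Si](C)(C)C(C)(C)C)CC[C@]12C | intermediate
19 | methyl 3β-hydroxy-9-epi-drim-7-en-11-oate | COC(=O)[C@@H]1C(C)=CC[C@H]2C(C)(C)[C@@H](O)CC[C@]12C | intermediate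
20 | methyl 3-oxo-9-epi-drim-7-en-11-oate | COC(=O)[C@@H]1C(C)=CC[C@H]2C(C)(C)C(=O)CC[C@]12C | intermediate
21 | methyl 3α-hydroxy-9-epi-drim-7-en-11-oate | COC(=O)[C@@H]1C(C)=CC[C@H]2C(C)(C)[C@H](O)CC[C@]12C | intermediate
22 | 9-epi-drim-7-ene-3α,11-diol | OC[C@@H]1C(C)=CC[C@H]2C(C)(C)[C@H](O)CC[C@]12C | intermediate
23 | isofraxidin (7-hydroxy-6,8-dimethoxycoumarin) | COc1cc2ccc(=O)oc2c(OC)c1O | starting material
24 | 7-[(3α-hydroxy-9-epi-drim-7-en-11-yl)oxy]-6,8-dimethoxy-2H-chromen-2-one | COc1cc2ccc(=O)oc2c(OC)c1OC[C@@H]1C(C)=CC[C@H]2C(C)(C)[C@H](O)CC[C@]12C | intermediate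
25 | 7-[(3α-acetoxy-9-epi-drim-7-en-11-yl)oxy]-6,8-dimethoxy-2H-chromen-2-one | COc1cc2ccc(=O)oc2c(OC)c1OC[C@@H]1C(C)=CC[C@H]2C(C)(C)[C@H](OC(C)=O)CC[C@]12C | target

**Step count**

Total: 20 steps. Longest linear sequence: 19 steps (steps 1–4 and 6–20, from 1 to 25); step 5 is a one-step side branch.

**Steps most likely to fail, with fallbacks**

Step 11 (cycloaddition). Three processes threaten it:
- Incomplete trans selectivity at the ring fusion (ester-endo transition states compete).
- Incomplete diene-face selectivity (C3 silyloxy axial instead of equatorial). That diastereomer has to be removed by chromatography before C3 is oxidised, because it would otherwise erode enantiomeric purity.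
- Slow reaction of the β,β-disubstituted dienophile, which gives time for enol ether loss or Z/E leakage of the enoate.

Fallback for the ring-fusion problem, setting out from triene 14: the thermolysate containing 15 and its cis-fused C5 epimer (5β-H, 8α-CH3) F1 would not be separated. It would be oxidised under Saegusa–Ito conditions (Pd(OAc)2, MeCN, rt). This removes the C5 stereocentre and should converge both adducts on methyl 3β-(tert-butyldimethylsilyloxy)-7-oxo-9-epi-drim-5-en-11-oate (C8 epimer mixture) F2. Dissolving-metal reduction (Li, NH3/THF, t-BuOH 1 equiv, –78 °C, two equivalents of metal so that the hindered ester survives) then protonates the C5 carbanion axially and should give the trans-fused ketone 16 together with its 8α-methyl epimer F3. The route is rejoined at 16; F3 gives the same triflate 17 in step 13. This correction works only for adducts that share the C9/C10 configuration of 15.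

Step 13 (enol triflate). The risk is proton loss toward C6 as well as C8, giving a mixture of Δ6 and Δ7 triflates. Fallback, setting out from ketone 16: the ketone would first be converted under equilibrating conditions (Me3SiCl, NaI, Et3N, MeCN, 40 °C) into the more substituted enol ether, methyl 3β-(tert-butyldimethylsilyloxy)-7-(trimethylsilyloxy)-9-epi-drim-7-en-11-oate F4. Its regiochemistry can be checked before committing. CsF and PhNTf2 in DME would then triflate the fluoride-released enolate without equilibration, and the route is rejoined at triflate 17.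

Step 19 (Mitsunobu). The risk is sluggish displacement at the β-branched, axial C11 by the di-ortho-substituted phenol, with competing loss of the allylic C9 hydrogen to give an exocyclic diene. Fallback, setting out from diol 22: the primary hydroxyl would be sulfonylated selectively (MsCl, Et3N, CH2Cl2, –20 °C) to 3α-hydroxy-9-epi-drim-7-en-11-yl methanesulfonate F5. This would be displaced by the preformed caesium phenoxide of isofraxidin 23 (Cs2CO3, NaI cat., DMF, 70 °C), and the route is rejoined at ether alcohol 24.

**Further compounds**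

F1 | step 11 | methyl 3β,7-bis(tert-butyldimethylsilyloxy)-9-epi-drim-6-en-11-oate, cis-fused C5 epimer (5β-H, 8α-CH3) | COC(=O)[C@@H]1[C@H](C)C(O[Si](C)(C)C(C)(C)C)=C[C@@H]2C(C)(C)[C@@H](O[Si](C)(C)C(C)(C)C)CC[C@]12C
F2 | step 11 | methyl 3β-(tert-butyldimethylsilyloxy)-7-oxo-9-epi-drim-5-en-11-oate (C8 epimer mixture) | COC(=O)[C@@H]1C(C)C(=O)C=C2C(C)(C)[C@@H](O[Si](C)(C)C(C)(C)C)CC[C@]12C
F3 | step 11 | methyl 3β-(tert-butyldimethylsilyloxy)-7-oxo-9-epi-driman-11-oate, 8α-methyl epimer | COC(=O)[C@@H]1[C@H](C)C(=O)C[C@H]2C(C)(C)[C@@H](O[Si](C)(C)C(C)(C)C)CC[C@]12C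
F4 | step 13 | methyl 3β-(tert-butyldimethylsilyloxy)-7-(trimethylsilyloxy)-9-epi-drim-7-en-11-oate | COC(=O)[C@@H]1C(C)=C(O[Si](C)(C)C)C[C@H]2C(C)(C)[C@@H](O[Si](C)(C)C(C)(C)C)CC[C@]12C
F5 | step 19 | 3α-hydroxy-9-epi-drim-7-en-11-yl methanesulfonate | CS(=O)(=O)OC[C@@H]1C(C)=CC[C@H]2C(C)(C)[C@H](O)CC[C@]12C
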